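The numbers of this flask are assumed; the flask was simulated.

I decided to count turnovers first, and this note to you is that count.

starting material 2.0 M; protic impurity 2.00 M; free catalyst 15 mol%

    starting material + free catalyst ⇌ catalyst intermediate A (K1 = 0.25 L mol⁻¹, k1 = 0.0037 L mol⁻¹ s⁻¹)
    catalyst intermediate A → catalyst intermediate B (k2 = 0.0022 s⁻¹)
    catalyst intermediate B ⇌ free catalyst + product (K3 = 0.39 M, k3 = 0.011 s⁻¹)
    starting material + protic impurity → quenched substrate (k4 = 0.0039 L mol⁻¹ s⁻¹)

1. the form that holds most of the catalyst when 30 % of the starting material are converted (free catalyst / catalyst intermediate B / catalyst intermediate A)
2. its share of the catalyst then

When I left the flask, starting material, protic impurity and free catalyst stood as charged. Leave the protic impurity alone: at the start it took starting material 7.0 times as fast as the forward binding step, so I timed the mark by that path. Taking that path by itself, with the two charges equal, the reciprocal of [starting material] grew steadily with 0.0039 L mol⁻¹ s⁻¹, and the mark came after 0.916 min. Binding counts as conversion too, so I knew this clock ran long.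

At 0.44 min⁻¹ per free catalyst, that time allowed 0.407 binding events per catalyst, with [starting material] as charged: this is the turnover count. It is below one. Reckoned with that rate held and binding taken as one-way, the free share comes to 66.6 %, which outweighs the bound forms together. So I committed to free catalyst as the resting state, with that figure as a low estimate, which is a different thing from the forecast's number.

The forecast gave free catalyst at 81 %, on this ground: “The protic impurity consumes starting material several times faster than the catalyst does”.

The simulation gave free catalyst at 81.5 %, with catalyst intermediate A at 17.5 % and catalyst intermediate B at 1.01 %.

My count of 0.407 belonged to a clock of 0.916 min. The flask reached the mark at 0.816 min, which makes the count 0.362 and the low estimate 69.6 %, below the share found. The path from starting material and protic impurity to quenched substrate held the rate down at the mark: in the run without it, the rate at 30 % conversion was 2.40 times the actual one, and the apparent order in free catalyst rose from 0.74 to 0.97.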